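## Retrosynthetic overview

1. Target 23 ⇒ tertiary alcohol 22 (chloroetherification closes the pyran last) ⇒ methyl ketone 19 + homoprenyl Grignard reagent (C11 set by Felkin–Anh addition).
2. 19 ⇒ enol triflate 15 (Heck acetylation, conjugate reduction, C7 equilibrated) ⇒ allylic alcohol 12 (reductive 1,3-transposition puts the alkene at C4=C5).
3. 12 ⇒ adduct 9 ⇒ achiral, mirror-symmetric 4-isocyanato-4-methylcyclohexadienone 6 + siloxy diene 8 by a catalytic enantioselective desymmetrizing Diels–Alder reaction (key step; builds ring A and sets C1, C6, C10).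
4. 6 ⇒ benzoic acid 1 (Birch reductive methylation, Curtius rearrangement, bis-allylic oxidation); the carboxyl carbon ends as the formyl carbon.
5. Ring order: ring B (from the arene), ring A (Diels–Alder), pyran.

Numbering: bicyclic intermediates are numbered like the carbon skeleton of the target. C1 and C6 are the ring-fusion carbons, C2–C5 complete ring A (C4 carries CH3), C7–C10 complete ring B (C7 carries the side chain, C10 carries N and CH3), and C11–C15 are the pyran carbons (C11 on C7, C14 = CHCl, C15 = CMe2). β is the face of the bicycle on which the nitrogen sits; α is the other face.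

Assumption: the (R)-oxazaborolidinium catalyst is taken to be the enantiomer that gives 9 as drawn; if the sense of induction is the reverse, its mirror image is used and nothing else changes.

## Route

Step 1
Reactants: 1 benzoic acid
Product: 3 1-methylcyclohexa-2,5-diene-1-carboxylic acid, via dilithium Birch enediolate 2 (not isolated)
Conditions: Li (3 equiv), NH3(l)/THF, −78 °C; MeI, −78 to 23 °C; aq. HCl
Reagents that add atoms: iodomethane, CI
Why: Birch reduction of the benzoate gives the cross-conjugated enediolate, which is C-methylated at the ipso carbon (Birch reductive alkylation), so the arene becomes a 1,4-diene that already holds the future C10 with its methyl group; no stereocentre is formed.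

Step 2
Reactants: 3 1-methylcyclohexa-2,5-diene-1-carboxylic acid
Product: 5 3-isocyanato-3-methylcyclohexa-1,4-diene, via acyl azide 4 (not isolated)
Conditions: (PhO)2P(O)N3, Et3N, PhMe, 0 to 23 °C, then 85 °C; short-path distillation
Reagents that add atoms: diphenylphosphoryl azide, [N-]=[N+]=NP(=O)(Oc1ccccc1)Oc1ccccc1
Why: Curtius rearrangement moves the quaternary carbon from the carbonyl carbon to nitrogen with loss of N2, which puts N on the future C10 and turns the old carboxyl carbon into the latent formyl carbon, and the tertiary isocyanate is a neutral, non-basic form of the formamide.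

Step 3
Reactants: 5 3-isocyanato-3-methylcyclohexa-1,4-diene
Product: 6 4-isocyanato-4-methylcyclohexa-2,5-dien-1-one
Conditions: pyridinium dichromate (C5H5NH)2Cr2O7 (turned over by the peroxide), anhydrous t-BuOOH, Celite, PhH, 23 °C
Reagents that add atoms: tert-butyl hydroperoxide, CC(C)(C)OO
Why: chromium-mediated allylic oxidation of the doubly allylic CH2 (the standard conversion of Birch 1,4-dienes into 4,4-disubstituted cyclohexadienones) gives the achiral dienone whose two enone arms are enantiotopic, and a hindered tertiary isocyanate does not add hydroperoxide without amine or tin catalysis.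

Step 4
Reactants: 7 (E)-2-methylbut-2-enal
Product: 8 (1E)-2-methyl-1-(triethylsilyloxy)buta-1,3-diene
Conditions: Et3SiOTf, Et3N, Et2O, 0 to 23 °C
Reagents that add atoms: triethylsilyl trifluoromethanesulfonate, CC[Si](CC)(CC)OS(=O)(=O)C(F)(F)F
Why: O-silylation of the enal and γ-deprotonation of the resulting oxocarbenium ion (silyl dienol ether formation) give the 1-siloxy diene, E at the enol ether as expected from the s-trans enal.

Step 5
Reactants: 6 4-isocyanato-4-methylcyclohexa-2,5-dien-1-one; 8 (1E)-2-methyl-1-(triethylsilyloxy)buta-1,3-diene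
Product: 9 cis-fused 10β-isocyanato-5β-(triethylsilyloxy) enone adduct
Conditions: (R)-o-tolyl-CBS-oxazaborolidine (20 mol %), Tf2NH (18 mol %), 8 (1.3 equiv), CH2Cl2, −78 to −40 °C; Et3N quench
Reagents that add atoms: none
Why: Proposed new method: the N-protonated oxazaborolidine binds the C7 carbonyl at the lone pair syn to one α-vinyl C–H and covers one face of that enone arm, so only the arm whose open face is also the intrinsically preferred one (anti to CH3, syn to the small electron-poor NCO) reacts, the siloxy diene adding endo with its CH2 terminus to the β-carbon C1 and its CH–OSi terminus to C6, which sets C1, C6 and C10 (1αH, 6αH, 10β-N) in one enantioselective desymmetrizing Diels–Alder reaction; the closest known chemistry is the Corey oxazaborolidinium-catalysed Diels–Alder reaction of quinone monoketals and cyclic enones with silyloxy dienes and the heteroatom-syn facial selectivity of 4-heteroatom-4-methylcyclohexadienones.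

Step 6
Reactants: 9 cis-fused 10β-isocyanato-5β-(triethylsilyloxy) enone adduct
Product: 12 10β-formamido-5β-hydroxy C7 enol triflate, via dilithium enolate amidate 10 (not isolated), via triethylsilyl ether triflate 11 (not isolated)
Conditions: LiBH(s-Bu)3 (2.3 equiv), THF, −78 to −30 °C; PhNTf2 (1.1 equiv), −78 to 0 °C; then 1 M HCl, THF, 23 °C
Reagents that add atoms: N-phenylbis(trifluoromethanesulfonimide), O=S(=O)(N(c1ccccc1)S(=O)(=O)C(F)(F)F)C(F)(F)F
Why: conjugate (1,4) hydride reduction of the remaining enone by the hindered trialkylborohydride gives the C7–C8 lithium enolate regiospecifically while the same reagent reduces the isocyanate to the N-lithio formamide, O-triflation of the enolate (faster than reaction at the hindered amidate) fixes the enol triflate at C7=C8, and the acidic work-up removes the silyl group; C1, C6 and C10 are untouched.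

Step 7
Reactants: 12 10β-formamido-5β-hydroxy C7 enol triflate
Product: 15 10β-formamido C7 enol triflate with the C4=C5 alkene, via Mitsunobu hydrazone adduct 13 (not isolated), via allylic diazene 14 (not isolated)
Conditions: 2-O2NC6H4SO2NHN=CMe2 (IPNBSH), PPh3, DEAD, THF, 0 to 23 °C; then CF3CH2OH/H2O (1:1), 23 °C
Reagents that add atoms: none
Why: Myers–Movassaghi reductive allylic transposition, in which Mitsunobu displacement of the C5 hydroxyl, hydrolytic loss of acetone and sulfinic acid to the monoalkyl diazene and its retro-ene loss of N2 deliver hydrogen to C3 and move the alkene to C4=C5; C5 becomes sp2, so either C5 epimer of 12 converges on 15.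

Step 8
Reactants: 15 10β-formamido C7 enol triflate with the C4=C5 alkene
Product: 17 7-acetyl C7=C8 enone, via 2-butoxy diene 16 (not isolated)
Conditions: Pd(OAc)2 (3 mol %), Ph2P(CH2)3PPh2 (6 mol %), n-butyl vinyl ether, Et3N, DMF, 70 °C; then 1 M HCl, THF, 0 °C
Reagents that add atoms: butyl vinyl ether, C=COCCCC; water, O
Why: Heck reaction of the alkenyl triflate with an alkyl vinyl ether under the triflate/bidentate-phosphine regime couples at the oxygen-bearing carbon, and hydrolysis of the enol ether unveils the methyl ketone that carries C11 and its methyl group; no stereocentre is formed.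

Step 9
Reactants: 17 7-acetyl C7=C8 enone
Product: 19 7α-acetyl methyl ketone (H7 β), via triethylsilyl enol ether 18 (not isolated)
Conditions: RhCl(PPh3)3 (2 mol %), Et3SiH, PhH, 50 °C; then K2CO3, MeOH, 23 °C
Reagents that add atoms: none
Why: rhodium-catalysed 1,4-hydrosilylation (Ojima) reduces only the conjugated C7=C8 bond, and methanolysis with base equilibration of the epimerisable C7 puts the acetyl group equatorial and trans to the C6–C5 bond, because the C7 epimer must accept either an axial acetyl group 1,3-diaxial to C2 or a syn-diaxial N/C5 contact in the cis-decalin.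

Step 10
Reactants: 19 7α-acetyl methyl ketone (H7 β); 20 5-bromo-2-methylpent-2-ene
Product: 22 (11R)-tertiary alcohol with the homoprenyl side chain, via homoprenylmagnesium bromide 21 (not isolated)
Conditions: 20 (3 equiv), Mg, THF, 23 °C; then 19, THF, −78 to −20 °C; aq. NH4Cl
Reagents that add atoms: none
Why: Grignard 1,2-addition under Felkin–Anh control, the nucleophile attacking the acetyl carbonyl anti to the bulky C6 substituent of C7 and past the C7–H, gives the 11R carbinol (adding CH3 last to the homoprenyl ketone would give 11S), and one equivalent of 21 is consumed by the formamide N–H.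

Step 11
Reactants: 22 (11R)-tertiary alcohol with the homoprenyl side chain
Product: 23 N-[(1R,4R,4aR,8aS)-4-[(2R,5S)-5-chloro-2,6,6-trimethyloxan-2-yl]-1,6-dimethyl-1,2,3,4,4a,7,8,8a-octahydronaphthalen-1-yl]formamide
Conditions: N-chlorosuccinimide (1.05 equiv), Ph3P=S (10 mol %), CH2Cl2, −20 °C; aq. Na2S2O3/NaHCO3
Reagents that add atoms: N-chlorosuccinimide, O=C1CCC(=O)N1Cl
Why: Lewis-base-catalysed chloroetherification, in which Markovnikov 6-endo capture of the side-chain chloronium ion by the C11 hydroxyl through a chair with the decalinyl group equatorial and anti addition places Cl equatorial at C14 (14S) and closes the pyran, while the ring-A alkene, shielded by the ring fusion and the C7 substituent and out of reach of the hydroxyl, is expected to react more slowly.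

## Compound list

1 | benzoic acid | O=C(O)c1ccccc1 | starting material
2 | dilithium (cyclohexa-2,5-dien-1-ylidene)methanediolate (Birch enediolate) | [Li+].[Li+].[O-]C([O-])=C1C=CCC=C1 | intermediate
3 | 1-methylcyclohexa-2,5-diene-1-carboxylic acid | CC1(C(=O)O)C=CCC=C1 | intermediate
4 | 1-methylcyclohexa-2,5-diene-1-carbonyl azide | CC1(C(=O)N=[N+]=[N-])C=CCC=C1 | intermediate
5 | 3-isocyanato-3-methylcyclohexa-1,4-diene | CC1(N=C=O)C=CCC=C1 | intermediate
6 | 4-isocyanato-4-methylcyclohexa-2,5-dien-1-one | CC1(N=C=O)C=CC(=O)C=C1 | intermediate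
7 | (E)-2-methylbut-2-enal (tiglic aldehyde) | C/C=C(\C)C=O | starting material
8 | (1E)-2-methyl-1-(triethylsilyloxy)buta-1,3-diene | C=C/C(C)=C/O[Si](CC)(CC)CC | intermediate
9 | cis-fused adduct: C7 ketone, C8=C9 and C3=C4 alkenes, 10β-NCO, 10α-CH3, 4-CH3, 5β-OSiEt3, H1 and H6 α | CC1=CC[C@@H]2[C@](C)(N=C=O)C=CC(=O)[C@@H]2[C@@H]1O[Si](CC)(CC)CC | intermediate
10 | dilithium salt of the C7(8) enolate and N-lithio formamide (5β-OSiEt3) | [Li+].[Li+].CC1=CC[C@@H]2[C@](C)([N-]C=O)CC=C([O-])[C@@H]2[C@@H]1O[Si](CC)(CC)CC | intermediate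
11 | C7 enol triflate (C7=C8), 10β-NHCHO, 5β-OSiEt3, C3=C4 | CC1=CC[C@@H]2[C@](C)(NC=O)CC=C(OS(=O)(=O)C(F)(F)F)[C@@H]2[C@@H]1O[Si](CC)(CC)CC | intermediate
12 | C7 enol triflate (C7=C8), 10β-NHCHO, 5β-OH, C3=C4 | CC1=CC[C@@H]2[C@](C)(NC=O)CC=C(OS(=O)(=O)C(F)(F)F)[C@@H]2[C@@H]1O | intermediate
13 | Mitsunobu adduct: 5α-N(SO2C6H4-2-NO2)N=CMe2 on the skeleton of 12 | CC1=CC[C@@H]2[C@](C)(NC=O)CC=C(OS(=O)(=O)C(F)(F)F)[C@@H]2[C@H]1N(N=C(C)C)S(=O)(=O)c1ccccc1[N+](=O)[O-] | intermediate
14 | 5α-diazene (N=NH) on the skeleton of 12 | CC1=CC[C@@H]2[C@](C)(NC=O)CC=C(OS(=O)(=O)C(F)(F)F)[C@@H]2[C@H]1N=N | intermediate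
15 | C7 enol triflate with C4=C5 and C7=C8, 10β-NHCHO, 10α-CH3, H1 and H6 α | CC1=C[C@H]2C(OS(=O)(=O)C(F)(F)F)=CC[C@@](C)(NC=O)[C@H]2CC1 | intermediate
16 | 7-(1-butoxyvinyl) diene (C4=C5, C7=C8) | CC1=C[C@H]2C(C(=C)OCCCC)=CC[C@@](C)(NC=O)[C@H]2CC1 | intermediate
17 | 7-acetyl enone (C7=C8 conjugated with the acetyl group, C4=C5) | CC1=C[C@H]2C(C(C)=O)=CC[C@@](C)(NC=O)[C@H]2CC1 | intermediate
18 | triethylsilyl enol ether of 19 (C7=C11, E/Z mixture) | CC1=C[C@H]2C(=C(C)O[Si](CC)(CC)CC)CC[C@@](C)(NC=O)[C@H]2CC1 | intermediate
19 | 7α-acetyl ketone (H7 β), ring B saturated, C4=C5 | CC1=C[C@H]2[C@H](C(C)=O)CC[C@@](C)(NC=O)[C@H]2CC1 | intermediate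
20 | 5-bromo-2-methylpent-2-ene | CC(C)=CCCBr | starting material
21 | (4-methylpent-3-en-1-yl)magnesium bromide | CC(C)=CCC[Mg]Br | intermediate
22 | 7α-[(2R)-2-hydroxy-6-methylhept-5-en-2-yl] formamide (11R) | CC1=C[C@H]2[C@H]([C@](C)(O)CCC=C(C)C)CC[C@@](C)(NC=O)[C@H]2CC1 | intermediate
23 | N-[(1R,4R,4aR,8aS)-4-[(2R,5S)-5-chloro-2,6,6-trimethyloxan-2-yl]-1,6-dimethyl-1,2,3,4,4a,7,8,8a-octahydronaphthalen-1-yl]formamide | CC1=C[C@H]2[C@H]([C@@]3(C)CC[C@H](Cl)C(C)(C)O3)CC[C@@](C)(NC=O)[C@H]2CC1 | target

## Step count and weakest steps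

Total: 11 steps. Longest linear sequence: 10 steps (steps 1–3 and 5–11; step 4 makes the diene).

Step 5 (desymmetrizing Diels–Alder) can fail through low ee, double addition, or loss of the diene to the strong acid. The fallback breaks the symmetry with hydride instead. Setting out from isocyanate 5, LiBHEt3 gives N-(1-methylcyclohexa-2,5-dien-1-yl)formamide F1, and the oxidation of step 3 gives 4-formamido-4-methylcyclohexa-2,5-dien-1-one F2. Copper hydride, CuH, made from Cu(OAc)2, DTBM-SEGPHOS (whichever enantiomer leads to the 1R product) and (EtO)2MeSiH with t-BuOH, reduces one of the two enantiotopic enone arms to N-[(1R)-1-methyl-4-oxocyclohex-2-en-1-yl]formamide F3. A substrate-controlled Diels–Alder reaction of F3 with 8 (Me2AlCl, 2.5 equiv, anti to the C10 methyl group) gives the ring-B-saturated cis-fused ketone F4. Kinetic deprotonation of F4 at the C8 methylene (KN(SiMe3)2, 2.2 equiv, −78 °C) and O-triflation with PhNTf2 rejoin the route at triethylsilyl ether triflate 11.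

Step 7 (reductive transposition) can fail because the Mitsunobu displacement is at a hindered allylic carbinol, and SN2′ attack would return the untransposed alkene. The fallback runs the transposition through a hydrazone. Setting out from 12, Dess–Martin periodinane gives the ring-A enone triflate F5 (C5 ketone conjugated with C3=C4), and TsNHNH2 gives its tosylhydrazone F6. Catecholborane followed by NaOAc·3H2O (Kabalka reduction: hydride to C5, loss of sulfinate, retro-ene of the C5 diazene with hydrogen delivery to C3) returns to the route at 15.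

Step 11 (chloroetherification) can fail through attack on the ring-A alkene, closure to the five-membered ether, or N-chlorination. The fallback builds the pyran by hemiketal formation and puts chlorine in by carbonyl chemistry that touches neither alkene. Setting out from 19, addition of [3-(2-methyl-1,3-dioxolan-2-yl)propyl]magnesium chloride F7 (from commercial 2-(3-chloropropyl)-2-methyl-1,3-dioxolane and Mg) gives, with the same Felkin–Anh sense, the 11R tertiary alcohol ketal F8. Aqueous acid unmasks the C15 methyl ketone, which closes onto the C11 hydroxyl as the six-membered lactol F9. Enamine-mediated α-chlorination at C14 (NCS, catalytic pyrrolidine) and equilibration of the epimerisable α-chloro centre give the 14-chloro lactol F10 with Cl equatorial. Me3Al/Me3SiOTf then methylates the C15 oxocarbenium ion to the gem-dimethyl pyran and arrives at 23.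

## Further compounds

F1 | step 5 | N-(1-methylcyclohexa-2,5-dien-1-yl)formamide | CC1(NC=O)C=CCC=C1
F2 | step 5 | 4-formamido-4-methylcyclohexa-2,5-dien-1-one | CC1(NC=O)C=CC(=O)C=C1
F3 | step 5 | N-[(1R)-1-methyl-4-oxocyclohex-2-en-1-yl]formamide | O=C1C=C[C@](C)(NC=O)CC1
F4 | step 5 | cis-fused ring-B-saturated C7 ketone, 10β-NHCHO, 5β-OSiEt3, C3=C4 | CC1=CC[C@@H]2[C@](C)(NC=O)CCC(=O)[C@@H]2[C@@H]1O[Si](CC)(CC)CC
F5 | step 7 | ring-A enone (C5 ketone, C3=C4) with the C7 enol triflate | CC1=CC[C@@H]2[C@](C)(NC=O)CC=C(OS(=O)(=O)C(F)(F)F)[C@@H]2C1=O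
F6 | step 7 | C5 tosylhydrazone of F5 | CC1=CC[C@@H]2[C@](C)(NC=O)CC=C(OS(=O)(=O)C(F)(F)F)[C@@H]2C1=NNS(=O)(=O)c1ccc(C)cc1
F7 | step 11 | [3-(2-methyl-1,3-dioxolan-2-yl)propyl]magnesium chloride | CC1(CCC[Mg]Cl)OCCO1
F8 | step 11 | (11R)-tertiary alcohol with the C15 ketone as its dioxolane | CC1=C[C@H]2[C@H]([C@](C)(O)CCCC3(C)OCCO3)CC[C@@](C)(NC=O)[C@H]2CC1
F9 | step 11 | six-membered lactol (C15 hemiketal, anomers) of the C11 hydroxy C15 ketone | CC1=C[C@H]2[C@H]([C@@]3(C)CCCC(C)(O)O3)CC[C@@](C)(NC=O)[C@H]2CC1
F10 | step 11 | (14S)-14-chloro lactol | CC1=C[C@H]2[C@H]([C@@]3(C)CC[C@H](Cl)C(C)(O)O3)CC[C@@](C)(NC=O)[C@H]2CC1
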